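**Strategy.** Ring A is built, not bought: its C6-OH/C7-OMe/C8-OH triad beside the carboxyl-bearing C8a is exactly what a 1,2,3-trioxygenated silyloxy diene delivers to an alkynoate. One thermal [4+2] cycloaddition with loss of methanol forms C4a–C5 and C8–C8a and closes benzene ring A on an acyclic 4-aryloxyhex-2-ynoate that already holds the C3 and C4 stereocentres, the C4–O–C6′ ether and the complete, silyl-protected lactone B. The same benzannulation, run first on a simpler alkynoate, also supplies lactone B, so both halves come from one lactate-derived syn-alkynol; Mitsunobu inversion at C4 sets the trans ring A.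

Key step: step 13

Remarks: unprimed locants refer to the ring A isochromanone (C1–C8a), primed locants to lactone B. Addition of a propiolate anion to an α-silyloxy aldehyde is expected to favour the anti (Felkin–Anh) carbinol, whereas Mitsunobu inversion needs the syn (4R,5R) carbinol; C4 is therefore set by oxidation and reagent-controlled reduction (steps 4 and 5).

**Step 1**
Reactants: 1 methyl (R)-lactate
Product: 2 methyl (2R)-2-(triethylsilyloxy)propanoate
Conditions: Et3SiCl, imidazole, CH2Cl2, 0 °C → rt
Reagents that add atoms: chlorotriethylsilane, CC[Si](CC)(CC)Cl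
Why: Imidazole-promoted O-silylation of a secondary alcohol is routine and does not touch the lactate stereocentre.

**Step 2**
Reactants: 2 methyl (2R)-2-(triethylsilyloxy)propanoate
Product: 3 (2R)-2-(triethylsilyloxy)propanal
Conditions: iBu2AlH (1.05 equiv), CH2Cl2, −78 °C; aq. potassium sodium tartrate; used at once
Reagents that add atoms: none
Why: Partial ester reduction with iBu2AlH at −78 °C stops at the aluminium hemiacetal, which gives the aldehyde only on work-up, a standard route to O-silyl lactaldehydes that keeps the α-stereocentre when the aldehyde is used immediately.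

**Step 3**
Reactants: 3 (2R)-2-(triethylsilyloxy)propanal; 4 methyl propiolate
Product: 5 methyl (5R)-4-hydroxy-5-(triethylsilyloxy)hex-2-ynoate (mixture of C4 epimers)
Conditions: 4, LiN(SiMe3)2, THF, −78 °C; then 3; AcOH, −78 °C
Reagents that add atoms: none
Why: Acetylide addition of lithiated methyl propiolate to an aldehyde is fast at −78 °C, and because the Felkin–Anh preference favours the unwanted anti epimer, C4 is left unassigned here and reset in steps 4 and 5.

**Step 4**
Reactants: 5 methyl (5R)-4-hydroxy-5-(triethylsilyloxy)hex-2-ynoate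
Product: 6 methyl (5R)-4-oxo-5-(triethylsilyloxy)hex-2-ynoate
Conditions: Dess–Martin periodinane, CH2Cl2, 0 °C → rt; used without storage
Reagents that add atoms: none
Why: Dess–Martin oxidation converts both C4 epimers of the propargylic alcohol into one ynone under non-basic conditions that should leave the enolisable C5 stereocentre intact.

**Step 5**
Reactants: 6 methyl (5R)-4-oxo-5-(triethylsilyloxy)hex-2-ynoate
Product: 7 methyl (4R,5R)-4-hydroxy-5-(triethylsilyloxy)hex-2-ynoate
Conditions: (S)-Alpine-Borane [B-isopinocampheyl-9-BBN from (−)-α-pinene] (2 equiv), THF, 0 °C → rt; then HOCH2CH2NH2, Et2O, 0 °C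
Reagents that add atoms: none
Why: Midland reduction of an alkynyl ketone, in which hydride passes from the pinanyl group through a six-membered boat-like transition state with the slim alkynyl group in the crowded position, so the reagent from (−)-α-pinene should give the carbinol sense that is S in simple alkynyl carbinols and 4R here (C5 outranks the alkyne), the same sense as the Felkin preference of the α-silyloxy ketone (syn).

**Step 6**
Reactants: 8 methyl methoxyacetate
Product: 9 methyl 2-methoxy-3-oxobutanoate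
Conditions: 8 (2.2 equiv), LiN(iPr)2 (2.2 equiv), THF, −78 °C; AcCl (1.0 equiv); aq. HCl
Reagents that add atoms: acetyl chloride, CC(=O)Cl
Why: Crossed Claisen C-acylation of a lithium ester enolate by an acid chloride, with the second equivalent of enolate taking up the acidic proton of the β-keto ester as it forms.

**Step 7**
Reactants: 9 methyl 2-methoxy-3-oxobutanoate
Product: 10 methyl 2-methoxy-3-(trimethylsilyloxy)but-2-enoate
Conditions: Me3SiCl, Et3N, toluene, rt; filter, concentrate
Reagents that add atoms: chlorotrimethylsilane, C[Si](C)(C)Cl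
Why: Enol silylation of a β-keto ester with Me3SiCl and Et3N is the standard first stage toward a 1,3-bis(silyloxy)diene.

**Step 8**
Reactants: 10 methyl 2-methoxy-3-(trimethylsilyloxy)but-2-enoate
Product: 11 1,2-dimethoxy-1,3-bis(trimethylsilyloxy)buta-1,3-diene
Conditions: LiN(iPr)2, THF, −78 °C; Me3SiCl, −78 °C → rt; used fresh
Reagents that add atoms: chlorotrimethylsilane, C[Si](C)(C)Cl
Why: γ-Deprotonation of the silyl enol ether by LiN(iPr)2 gives the ester dienolate, whose O-silylation creates the ketene acetal terminus of the bis(silyloxy)diene (the usual two-stage preparation of such dienes).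

**Step 9**
Reactants: 7 methyl (4R,5R)-4-hydroxy-5-(triethylsilyloxy)hex-2-ynoate
Product: 12 methyl (4R,5R)-4-(tert-butyldimethylsilyloxy)-5-(triethylsilyloxy)hex-2-ynoate
Conditions: tBuMe2SiOTf, 2,6-lutidine, CH2Cl2, −78 → 0 °C
Reagents that add atoms: tert-butyldimethylsilyl triflate, CC(C)(C)[Si](C)(C)OS(=O)(=O)C(F)(F)F
Why: Silyl triflate with a hindered pyridine protects the propargylic hydroxyl with retention at C4 and avoids nucleophilic bases that would add to the ynoate.

**Step 10**
Reactants: 12 methyl (4R,5R)-4-(tert-butyldimethylsilyloxy)-5-(triethylsilyloxy)hex-2-ynoate; 11 1,2-dimethoxy-1,3-bis(trimethylsilyloxy)buta-1,3-diene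
Product: 15 methyl 6-[(1R,2R)-1-(tert-butyldimethylsilyloxy)-2-(triethylsilyloxy)propyl]-2,4-dihydroxy-3-methoxybenzoate, via cyclohexadiene cycloadduct 13 (not isolated), via aryl bis(trimethylsilyl) ether 14 (not isolated)
Conditions: 11 (2.5 equiv), toluene, 90 °C, sealed tube; then MeOH, AcOH (cat.), rt
Reagents that add atoms: none
Why: Diels–Alder cycloaddition/aromatisation of a 1-methoxy-1,3-bis(silyloxy)diene with an alkynoate, in which the CH2 terminus bonds to the β-carbon and the ketene acetal carbon to the α-carbon, methanol is lost and mild methanolysis frees both phenols while the alkyl silyl ethers and both stereocentres stay untouched; the step also rehearses the key step on a simpler substrate.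

**Step 11**
Reactants: 15 methyl 6-[(1R,2R)-1-(tert-butyldimethylsilyloxy)-2-(triethylsilyloxy)propyl]-2,4-dihydroxy-3-methoxybenzoate
Product: 17 (3R,4R)-4-(tert-butyldimethylsilyloxy)-6,8-dihydroxy-7-methoxy-3-methylisochroman-1-one (lactone B phenol), via hydroxy ester 16 (not isolated)
Conditions: PPTS (0.2 equiv), MeOH, rt; evaporate; toluene, 70 °C
Reagents that add atoms: none
Why: A secondary triethylsilyl ether is cleaved by PPTS in methanol far faster than a secondary tert-butyldimethylsilyl ether, and the freed hydroxyl then lactonizes under acid catalysis onto the neighbouring salicylate ester, which can give only the six-membered lactone because the benzylic oxygen stays silylated; no stereocentre is involved.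

**Step 12**
Reactants: 7 methyl (4R,5R)-4-hydroxy-5-(triethylsilyloxy)hex-2-ynoate; 17 (3R,4R)-4-(tert-butyldimethylsilyloxy)-6,8-dihydroxy-7-methoxy-3-methylisochroman-1-one
Product: 18 methyl (4S,5R)-4-{[(3R,4R)-4-(tert-butyldimethylsilyloxy)-8-hydroxy-7-methoxy-3-methyl-1-oxoisochroman-6-yl]oxy}-5-(triethylsilyloxy)hex-2-ynoate
Conditions: PPh3, DIAD, toluene, 0 °C (betaine preformed); then 17; then 7, 0 °C → rt
Reagents that add atoms: none
Why: Mitsunobu etherification of a secondary propargylic alcohol by a phenol proceeds by SN2 displacement of the oxyphosphonium group with inversion (4R to 4S), ionisation being disfavoured by the electron-poor alkyne, and the free, more acidic C6′ hydroxyl reacts in preference to the C8′ hydroxyl that is hydrogen-bonded to the lactone carbonyl.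

**Step 13**
Reactants: 18 methyl (4S,5R)-4-{[(3R,4R)-4-(tert-butyldimethylsilyloxy)-8-hydroxy-7-methoxy-3-methyl-1-oxoisochroman-6-yl]oxy}-5-(triethylsilyloxy)hex-2-ynoate; 11 1,2-dimethoxy-1,3-bis(trimethylsilyloxy)buta-1,3-diene
Product: 22 methyl 6-[(1S,2R)-1-{[(3R,4R)-4-(tert-butyldimethylsilyloxy)-8-hydroxy-7-methoxy-3-methyl-1-oxoisochroman-6-yl]oxy}-2-(triethylsilyloxy)propyl]-2,4-dihydroxy-3-methoxybenzoate, via C8′ trimethylsilyl ether 19 (not isolated), via cyclohexadiene cycloadduct 20 (not isolated), via aryl tris(trimethylsilyl) ether 21 (not isolated)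
Conditions: BSA [N,O-bis(trimethylsilyl)acetamide] (1.5 equiv), toluene, 50 °C; then 11 (3 equiv), 90 °C, sealed tube; then MeOH, AcOH (cat.), rt
Reagents that add atoms: none
Why: The electron-rich diene 11 and the ester-polarised alkyne of 19 should combine in a normal-electron-demand, strongly asynchronous [4+2] cycloaddition in which the unsubstituted CH2 terminus (future C5) bonds to the alkynoate β-carbon (future C4a) and the ketene acetal carbon (future C8) to the α-carbon (future C8a), giving cyclohexa-1,4-diene 20. The mixed ketal at C8 then expels methanol across C8/C5 to aromatise to 21, and methanolysis of the three aryl trimethylsilyl ethers frees the C6, C8 and C8′ phenols; the closest known reaction type is the Diels–Alder/aromatisation of 1-alkoxy-1,3-bis(silyloxy)butadienes with acetylenic esters to give resorcylate esters. Ring A is closed by this intermolecular [4+2] annulation, both new bonds going to the two alkyne carbons of an open chain, so no ring-size or tether constraint applies. No stereocentre is created, since the sp3 ketal carbon of 20 disappears on aromatisation, and C3, C4, C3′ and C4′ are spectators under neutral thermal conditions. The only selectivity needed is head-to-head regiochemistry, secured because the most nucleophilic and least hindered diene terminus (CH2) matches the most electrophilic alkyne carbon (β to the ester), while the methoxy group is the one expelled from C8, as is general for 1-methoxy-1-silyloxy dienes, so that C8 ends as a phenol next to the ester. Holding the temperature at 90 °C should keep the [3,3] rearrangement open to an aryl propargyl ether out of reach, and silylating the acidic C8′ phenol in the flask stops it from protonating the ketene acetal.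

**Step 14**
Reactants: 22 methyl 6-[(1S,2R)-1-{[(3R,4R)-4-(tert-butyldimethylsilyloxy)-8-hydroxy-7-methoxy-3-methyl-1-oxoisochroman-6-yl]oxy}-2-(triethylsilyloxy)propyl]-2,4-dihydroxy-3-methoxybenzoate
Product: 24 (3R,4S)-4-{[(3R,4R)-4-(tert-butyldimethylsilyloxy)-8-hydroxy-7-methoxy-3-methyl-1-oxoisochroman-6-yl]oxy}-6,8-dihydroxy-7-methoxy-3-methylisochroman-1-one, via seco hydroxy ester 23 (not isolated)
Conditions: PPTS (0.3 equiv), MeOH, rt; evaporate; toluene, 70 °C
Reagents that add atoms: none
Why: As in step 11, selective acid methanolysis of the triethylsilyl ether followed by acid-catalysed lactonization of the C3 hydroxyl onto the ring A methyl salicylate closes the six-membered lactone, the C4 oxygen being blocked as the aryl ether and the C4′ silyl ether kept on so that lactone B cannot rearrange to a phthalide.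

**Step 15**
Reactants: 24 (3R,4S)-4-{[(3R,4R)-4-(tert-butyldimethylsilyloxy)-8-hydroxy-7-methoxy-3-methyl-1-oxoisochroman-6-yl]oxy}-6,8-dihydroxy-7-methoxy-3-methylisochroman-1-one
Product: 25 (3R,4S)-4-{[(3R,4R)-4,8-dihydroxy-7-methoxy-3-methyl-1-oxoisochroman-6-yl]oxy}-6,8-dihydroxy-7-methoxy-3-methylisochroman-1-one (CNP0139537.4)
Conditions: HF·pyridine, THF/pyridine, 0 °C → rt
Reagents that add atoms: none
Why: Fluoride cleavage of a secondary silyl ether with buffered HF·pyridine is mildly acidic, so no alkoxide forms next to lactone B and neither the stereocentres nor the benzylic aryl ether should be disturbed.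

**Compound list**

1 | methyl (R)-lactate | C[C@@H](O)C(=O)OC | starting material
2 | methyl (2R)-2-(triethylsilyloxy)propanoate | C[C@@H](O[Si](CC)(CC)CC)C(=O)OC | intermediate
3 | (2R)-2-(triethylsilyloxy)propanal | C[C@@H](O[Si](CC)(CC)CC)C=O | intermediate
4 | methyl propiolate | COC(=O)C#C | starting material
5 | methyl (5R)-4-hydroxy-5-(triethylsilyloxy)hex-2-ynoate (C4 epimers) | COC(=O)C#CC(O)[C@@H](C)O[Si](CC)(CC)CC | intermediate
6 | methyl (5R)-4-oxo-5-(triethylsilyloxy)hex-2-ynoate | COC(=O)C#CC(=O)[C@@H](C)O[Si](CC)(CC)CC | intermediate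
7 | methyl (4R,5R)-4-hydroxy-5-(triethylsilyloxy)hex-2-ynoate | COC(=O)C#C[C@@H](O)[C@@H](C)O[Si](CC)(CC)CC | intermediate
8 | methyl methoxyacetate | COCC(=O)OC | starting material
9 | methyl 2-methoxy-3-oxobutanoate | COC(C(C)=O)C(=O)OC | intermediate
10 | methyl 2-methoxy-3-(trimethylsilyloxy)but-2-enoate | COC(=O)C(OC)=C(C)O[Si](C)(C)C | intermediate
11 | 1,2-dimethoxy-1,3-bis(trimethylsilyloxy)buta-1,3-diene | C=C(O[Si](C)(C)C)C(OC)=C(OC)O[Si](C)(C)C | intermediate
12 | methyl (4R,5R)-4-(tert-butyldimethylsilyloxy)-5-(triethylsilyloxy)hex-2-ynoate | COC(=O)C#C[C@@H](O[Si](C)(C)C(C)(C)C)[C@@H](C)O[Si](CC)(CC)CC | intermediate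
13 | methyl 2-[(1R,2R)-1-(tert-butyldimethylsilyloxy)-2-(triethylsilyloxy)propyl]-5,6-dimethoxy-4,6-bis(trimethylsilyloxy)cyclohexa-1,4-diene-1-carboxylate | COC(=O)C1=C(CC(O[Si](C)(C)C)=C(OC)C1(OC)O[Si](C)(C)C)[C@@H](O[Si](C)(C)C(C)(C)C)[C@@H](C)O[Si](CC)(CC)CC | intermediate
14 | methyl 6-[(1R,2R)-1-(tert-butyldimethylsilyloxy)-2-(triethylsilyloxy)propyl]-3-methoxy-2,4-bis(trimethylsilyloxy)benzoate | COC(=O)c1c(O[Si](C)(C)C)c(OC)c(O[Si](C)(C)C)cc1[C@@H](O[Si](C)(C)C(C)(C)C)[C@@H](C)O[Si](CC)(CC)CC | intermediate
15 | methyl 6-[(1R,2R)-1-(tert-butyldimethylsilyloxy)-2-(triethylsilyloxy)propyl]-2,4-dihydroxy-3-methoxybenzoate | COC(=O)c1c(O)c(OC)c(O)cc1[C@@H](O[Si](C)(C)C(C)(C)C)[C@@H](C)O[Si](CC)(CC)CC | intermediate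
16 | methyl 6-[(1R,2R)-1-(tert-butyldimethylsilyloxy)-2-hydroxypropyl]-2,4-dihydroxy-3-methoxybenzoate | COC(=O)c1c(O)c(OC)c(O)cc1[C@@H](O[Si](C)(C)C(C)(C)C)[C@@H](C)O | intermediate
17 | (3R,4R)-4-(tert-butyldimethylsilyloxy)-6,8-dihydroxy-7-methoxy-3-methylisochroman-1-one | COc1c(O)cc2c(c1O)C(=O)O[C@H](C)[C@@H]2O[Si](C)(C)C(C)(C)C | intermediate
18 | methyl (4S,5R)-4-{[(3R,4R)-4-(tert-butyldimethylsilyloxy)-8-hydroxy-7-methoxy-3-methyl-1-oxoisochroman-6-yl]oxy}-5-(triethylsilyloxy)hex-2-ynoate | COC(=O)C#C[C@H](Oc1cc2c(c(O)c1OC)C(=O)O[C@H](C)[C@@H]2O[Si](C)(C)C(C)(C)C)[C@@H](C)O[Si](CC)(CC)CC | intermediate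
19 | C8′-O-trimethylsilyl ether of 18 | COC(=O)C#C[C@H](Oc1cc2c(c(O[Si](C)(C)C)c1OC)C(=O)O[C@H](C)[C@@H]2O[Si](C)(C)C(C)(C)C)[C@@H](C)O[Si](CC)(CC)CC | intermediate
20 | cyclohexa-1,4-diene cycloadduct of 19 and 11 | COC(=O)C1=C(CC(O[Si](C)(C)C)=C(OC)C1(OC)O[Si](C)(C)C)[C@H](Oc1cc2c(c(O[Si](C)(C)C)c1OC)C(=O)O[C@H](C)[C@@H]2O[Si](C)(C)C(C)(C)C)[C@@H](C)O[Si](CC)(CC)CC | intermediate
21 | tris(trimethylsilyl) ether of 22 (C6-O, C8-O, C8′-O) | COC(=O)c1c(O[Si](C)(C)C)c(OC)c(O[Si](C)(C)C)cc1[C@H](Oc1cc2c(c(O[Si](C)(C)C)c1OC)C(=O)O[C@H](C)[C@@H]2O[Si](C)(C)C(C)(C)C)[C@@H](C)O[Si](CC)(CC)CC | intermediate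
22 | methyl 6-[(1S,2R)-1-{[(3R,4R)-4-(tert-butyldimethylsilyloxy)-8-hydroxy-7-methoxy-3-methyl-1-oxoisochroman-6-yl]oxy}-2-(triethylsilyloxy)propyl]-2,4-dihydroxy-3-methoxybenzoate | COC(=O)c1c(O)c(OC)c(O)cc1[C@H](Oc1cc2c(c(O)c1OC)C(=O)O[C@H](C)[C@@H]2O[Si](C)(C)C(C)(C)C)[C@@H](C)O[Si](CC)(CC)CC | intermediate
23 | methyl 6-[(1S,2R)-1-{[(3R,4R)-4-(tert-butyldimethylsilyloxy)-8-hydroxy-7-methoxy-3-methyl-1-oxoisochroman-6-yl]oxy}-2-hydroxypropyl]-2,4-dihydroxy-3-methoxybenzoate | COC(=O)c1c(O)c(OC)c(O)cc1[C@H](Oc1cc2c(c(O)c1OC)C(=O)O[C@H](C)[C@@H]2O[Si](C)(C)C(C)(C)C)[C@@H](C)O | intermediate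
24 | (3R,4S)-4-{[(3R,4R)-4-(tert-butyldimethylsilyloxy)-8-hydroxy-7-methoxy-3-methyl-1-oxoisochroman-6-yl]oxy}-6,8-dihydroxy-7-methoxy-3-methylisochroman-1-one | COc1c(O)cc2c(c1O)C(=O)O[C@H](C)[C@H]2Oc1cc2c(c(O)c1OC)C(=O)O[C@H](C)[C@@H]2O[Si](C)(C)C(C)(C)C | intermediate
25 | (3R,4S)-4-{[(3R,4R)-4,8-dihydroxy-7-methoxy-3-methyl-1-oxoisochroman-6-yl]oxy}-6,8-dihydroxy-7-methoxy-3-methylisochroman-1-one (CNP0139537.4) | COc1c(O)cc2c(c1O)C(=O)O[C@H](C)[C@H]2Oc1cc2c(c(O)c1OC)C(=O)O[C@H](C)[C@@H]2O | target

**Totals.** 15 steps in all; longest linear sequence 12 steps (steps 1–5 and 9–15, from methyl (R)-lactate).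

**Steps most likely to fail**

Step 13. The cycloaddition at the hindered β-carbon may be too slow, so that prolonged heating brings on the [3,3] rearrangement of the aryl propargyl ether or decay of the diene before ring A forms. The fallback abandons the de novo construction of ring A and makes the C4–O–C6′ bond last, using lactone B phenol 17 for both halves. It sets out from 17: acetylation of both phenols (Ac2O, pyridine, DMAP) would give (3R,4R)-4-(tert-butyldimethylsilyloxy)-7-methoxy-3-methyl-1-oxoisochromane-6,8-diyl diacetate F1; HF·pyridine would free the benzylic hydroxyl to give (3R,4R)-4-hydroxy-7-methoxy-3-methyl-1-oxoisochromane-6,8-diyl diacetate F2; Mitsunobu etherification of F2 with a second molecule of 17 (PPh3, DIAD) would invert C4 (4R to 4S) and give the bis-lactone diacetate F3; K2CO3 in MeOH at 0 °C would remove both acetates. The fallback comes back to the route at 24.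

Step 10. The same cycloaddition on the doubly silyloxy-substituted ynoate may stall for steric reasons, or the diene may be consumed by protodesilylation before it adds. The fallback is a base-mediated Michael–Claisen annulation (the classical orsellinate construction) of 12 with commercial methyl 4-methoxyacetoacetate (NaH, THF, 0 → 50 °C). Conjugate addition of the keto ester α-carbon to the ynoate β-carbon would give dimethyl 4-(methoxyacetyl)-3-[(1R,2R)-1-(tert-butyldimethylsilyloxy)-2-(triethylsilyloxy)propyl]pent-2-enedioate F4, whose methoxy-bearing carbanion closes onto the unsaturated ester, loses methanol and tautomerises to the arene. It sets out from 12 and comes back at 15.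

Step 12. Substitution at the hindered secondary carbinol may be slow, letting elimination, SN2′ attack or addition of the phosphine to the ynoate take over. The fallback separates activation from displacement: 7 with Tf2O and 2,6-lutidine at −78 °C would give methyl (4R,5R)-5-(triethylsilyloxy)-4-(trifluoromethylsulfonyloxy)hex-2-ynoate F5, used cold, and the mono-phenoxide of 17 (Cs2CO3, one equivalent, THF/DMF, −40 °C) would displace the triflate with inversion, the electron-poor alkyne disfavouring ionisation. It sets out from 7 and comes back at 18.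

**Further compounds**

F1 | step 13 | (3R,4R)-4-(tert-butyldimethylsilyloxy)-7-methoxy-3-methyl-1-oxoisochromane-6,8-diyl diacetate | COc1c(OC(C)=O)cc2c(c1OC(C)=O)C(=O)O[C@H](C)[C@@H]2O[Si](C)(C)C(C)(C)C
F2 | step 13 | (3R,4R)-4-hydroxy-7-methoxy-3-methyl-1-oxoisochromane-6,8-diyl diacetate | COc1c(OC(C)=O)cc2c(c1OC(C)=O)C(=O)O[C@H](C)[C@@H]2O
F3 | step 13 | (3R,4S)-4-{[(3R,4R)-4-(tert-butyldimethylsilyloxy)-8-hydroxy-7-methoxy-3-methyl-1-oxoisochroman-6-yl]oxy}-7-methoxy-3-methyl-1-oxoisochromane-6,8-diyl diacetate | COc1c(OC(C)=O)cc2c(c1OC(C)=O)C(=O)O[C@H](C)[C@H]2Oc1cc2c(c(O)c1OC)C(=O)O[C@H](C)[C@@H]2O[Si](C)(C)C(C)(C)C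
F4 | step 10 | dimethyl 4-(methoxyacetyl)-3-[(1R,2R)-1-(tert-butyldimethylsilyloxy)-2-(triethylsilyloxy)propyl]pent-2-enedioate | COCC(=O)C(C(=O)OC)C(=CC(=O)OC)[C@@H](O[Si](C)(C)C(C)(C)C)[C@@H](C)O[Si](CC)(CC)CC
F5 | step 12 | methyl (4R,5R)-5-(triethylsilyloxy)-4-(trifluoromethylsulfonyloxy)hex-2-ynoate | COC(=O)C#C[C@@H](OS(=O)(=O)C(F)(F)F)[C@@H](C)O[Si](CC)(CC)CC
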